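## Structural features

The target is a trans-fused bicyclo[5.3.0]decane of the daucane type. A cyclopentane (C1–C5) shares the C1–C5 bond with a cycloheptane (C5, C6, C7, C8, C9, C10, C1). C1 is a methyl-bearing quaternary fusion carbon and C5 a fusion methine whose hydrogen lies on the opposite face. The seven stereocentres form two contiguous groups. The first is C1, C4 (tertiary carbinol with isopropyl, hydroxyl cis to the C1 methyl), C5 and C6 (α-isovalerate). The second is C8 and C9 (α-epoxide, methyl on C8) and C10 (α-acetate, next to quaternary C1). Fragile groups are the trisubstituted epoxide beside an acetate (acid, nucleophiles) and two different esters (base, hydride). At the ketone oxidation level the β-hydroxy carbonyl relation between C4 and C6 is also fragile (dehydration, retro-aldol, migration of a neighbouring double bond). The real difficulty is the C4–C5–C6 array: the 4β-hydroxyl syn to the angular methyl, the trans ring fusion and the 1,3-anti diol. Two secondary hydroxyls (C6, C10) must also carry different acyl groups. The key step exploits that C7 is the only ring methylene lying between two carbons (C6 and C8) that can both be trigonal. The seven-membered ring can therefore be written as a 1,4-cycloheptadiene (C5=C6, C8=C9). In it the bond from quaternary C1 to C10 is made by a Cope shift, C7–C8 is made by cyclopropanation, and C4 and C6 already carry oxygen.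

## Logic of the disconnections

23 to 22: the C6 O–acyl bond is cut last, because the isovalerate is the group least tolerant of hydride and base. This leaves 22 with a single free secondary hydroxyl. The forward acylation must leave the tertiary C4 hydroxyl, the epoxide and the acetate alone.

22 to 21 to 20: the O–Si bond at C6 and the C10 O–acetyl bond are cut. The two secondary hydroxyls are told apart by the order in which they appear (C6 first, silylated; C10 later, acetylated), not by their reactivity. The forward steps need an acetylation of a neopentyl alcohol and a fluoride desilylation that spares epoxide and acetate.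

20 to 19: both C–O bonds of the epoxide (C8–O, C9–O) are cut. The epoxide is cis to the C10 oxygen, so it is assigned to hydroxyl-directed oxygen transfer. Two stereocentres disappear. The forward step must deliver oxygen syn to the C10 hydroxyl and not oxidise that alcohol.

19 to 18 to 17 to 16: the C8 methyl is traced back to the ester carbon of 16. The carbenoid of the key step needs an acceptor on exactly this carbon. The forward steps must reduce the ester and then replace only the primary allylic hydroxyl by hydrogen, by direct and not allylic substitution.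

16 to 15: the C10–O bond is cut. C10 is the γ-carbon of the unsaturated ester, the allylic position that an ene reaction starting at C8 can reach. One stereocentre is removed. The forward oxidation must be γ-selective and occur on the α-face.

15 to 14 to 13: the silyl group is removed and the C6–H bond is cut back to the ketone. The 1,3-anti relation of the C4 and C6 oxygens is the signature of hydride delivery from a borohydride bound to the C4 hydroxyl. The forward reduction must be internal, and quick enough that the β,γ-unsaturated ketone does not isomerise.

13 to 12 to 11: the C5–H bond is replaced by C5–Br and then by the C5=C6 enol ether. The ketone has to be released without acid, since acid would ionise the tertiary allylic alcohol of 11 and transpose the enone. The forward steps need bromination of the enol ether at neutral pH and protonation of a chelated enolate on the α-face.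

11 to 10: the C4–isopropyl bond is cut. Three carbons and the C4 stereocentre are removed and the vinylogous ester of 10 is reached. The nucleophile must add 1,2, from the α-face, and spare the methyl ester.

10 to 9 to 4 + 8: C1–C10 and C7–C8 are cut (the key disconnection). The seven-membered ring, the quaternary C1 and the oxygen at C4 and C6 come from two achiral fragments. The forward step must attack the enol ether olefin only, on one enantioface, and give the cis-divinylcyclopropane. 4 is kept as the ethyl enol ether. A silyl enol ether would be easier to unmask, but it cannot be made regioselectively from the corresponding 2-acetyl enone (four enolisable positions), whereas 3 delivers the ethyl enol ether unambiguously.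

4 to 2 + 3, 2 to 1: the sp2–sp2 bond C5–C6 is cut (cross-coupling), then the C–I bond. Both steps are standard for α-iodo enones. 4 must be kept away from acid.

8 to 7 to 6 to 5: the vinyl C=C (dehydration), the carbinol C–H (reduction) and the C=N2 bond (diazo transfer) are cut in turn. 8 cyclises on standing and must be made cold and used at once.

## Other disconnections considered

Alternative 1: The cut is at C5–C6 and the C4–O bond, the C4–C5–C6 β-hydroxy ketone being read as a masked aldol; C9–C10 would be closed later. In the forward key step the nitrile oxide A3 adds across the C4=C5 bond of the cyclopentene A2 to give the isoxazoline A1. In its favour, the addition is suprafacial, so the C4 oxygen and the C5–C6 bond arrive on the same face. The C4/C5 relationship, which the chosen plan must win by a selective addition and a selective protonation, is then fixed by the mechanism; on this point the alternative is the better plan. N–O cleavage would expose the same C4-hydroxyl/C6-ketone array without a migrating olefin beside it, and the directed reduction at C6 would be the same, which is an equal point. Against it, an intermolecular addition to a hindered trisubstituted olefin next to a quaternary carbon is slow and competes with dimerisation of A3. The C1 stereocentre of A2 must be made separately. The seven-membered ring still has to be closed at C9–C10 with an open question at C10. On structure, it builds the five-membered ring first and appends the larger ring. On mechanism, it relies on a stereospecific cycloaddition where the chosen plan relies on catalyst control. On step economy it is longer, since the chosen plan has the whole carbon skeleton after step 6.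

Alternative 2: The cut is at C6–C7 and C8–C9, with a temporary C6–O–C9 bridge. In the forward key step Rh2(OAc)4 turns the diazoketone A5 into a carbenoid that is captured by the C6 aldehyde oxygen, and the six-membered carbonyl ylide adds isopropenyl acetate A6 to give the bridged ketone A4. In its favour, C1, C4 and C5 are set on a simple cyclopentane before the key step, so the trans relation across C1–C5 and the C4 carbinol are not left to late steps; on this point it is the better plan. The aldehyde oxygen becomes the C6 oxygen with fixed configuration. C8 arrives with its methyl and an oxygen, and C10 as a ketone. Against it, the regiochemistry with a 1,1-disubstituted enol acetate is not certain. The bridge must be excised (reductive C9–O cleavage next to the ketone, loss of acetate). The C10 ketone would then have to be reduced from the β-face, past the angular methyl. A5 carries three contiguous stereocentres and an epimerisable centre next to the aldehyde, so the difficulty moves into the precursor. On structure it is the most faithful to the oxygen pattern of the target. On mechanism it exchanges one rhodium carbenoid cascade for another. On step economy it is longer before the key step and similar after it.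

Key step: step 6

Conventions and assumption. Daucane locants are used for all bicyclic compounds (C1 methylated fusion carbon, C2, C3, C4, C5 fusion CH, then C6–C10 around the seven-membered ring); β is the face of the C1 methyl, α the opposite face. Assumption: the usual model for vinyl ethers and styrenes with prolinate catalysts points to Rh2(S-DOSP)4 for the C1 configuration drawn; should the first batch of 10 prove antipodal, Rh2(R-DOSP)4 is used and nothing else changes. Structure check: the constitutions of 4, 8 and 10 and the C1 descriptor of 10 match the target atom by atom and need no correction.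

## Route

Step 1
Reactants: 1 3-methylcyclopent-2-en-1-one
Product: 2 2-iodo-3-methylcyclopent-2-en-1-one
Conditions: I2, pyridine, CH2Cl2, 0 °C → rt
Reagents that add atoms: iodine, II
Why: α-Iodination of an enone by conjugate addition of pyridine, iodination of the enolate and elimination (Johnson iodination); only C2 can react.

Step 2
Reactants: 2 2-iodo-3-methylcyclopent-2-en-1-one; 3 tributyl(1-ethoxyvinyl)stannane
Product: 4 2-(1-ethoxyvinyl)-3-methylcyclopent-2-en-1-one
Conditions: Pd(PPh3)4 (5 mol %), CuI (10 mol %), CsF, DMF, 45 °C; chromatography on Et3N-washed silica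
Reagents that add atoms: none
Why: Stille coupling of an α-iodo enone with an α-alkoxyvinylstannane under copper/fluoride promotion; the enol ether is kept away from acid throughout.

Step 3
Reactants: 5 methyl acetoacetate
Product: 6 methyl 2-diazo-3-oxobutanoate
Conditions: 4-acetamidobenzenesulfonyl azide, Et3N, MeCN, 0 °C → rt
Reagents that add atoms: 4-acetamidobenzenesulfonyl azide, CC(=O)Nc1ccc(cc1)S(=O)(=O)N=[N+]=[N-]
Why: Regitz diazo transfer to an active methylene compound.

Step 4
Reactants: 6 methyl 2-diazo-3-oxobutanoate
Product: 7 methyl 2-diazo-3-hydroxybutanoate (racemic)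
Conditions: NaBH4, MeOH, 0 °C
Reagents that add atoms: none
Why: Borohydride reduces the ketone and leaves the diazo ester untouched; the new carbinol centre is lost in the next step.

Step 5
Reactants: 7 methyl 2-diazo-3-hydroxybutanoate
Product: 8 methyl 2-diazobut-3-enoate
Conditions: POCl3, Et3N, CH2Cl2, 0 °C; kept cold as a hydrocarbon solution and used at once
Reagents that add atoms: none
Why: Dehydration through the dichlorophosphate gives the vinyldiazoacetate; immediate use avoids its cyclisation to a pyrazole.

Step 6
Reactants: 4 2-(1-ethoxyvinyl)-3-methylcyclopent-2-en-1-one; 8 methyl 2-diazobut-3-enoate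
Product: 10 methyl 6-ethoxy-1β-methyl-4-oxobicyclo[5.3.0]deca-5,8-diene-8-carboxylate (daucane locants; C1 quaternary), via cis-divinylcyclopropane 9 (not isolated)
Conditions: Rh2(S-DOSP)4, dirhodium tetrakis[(S)-N-(4-dodecylphenylsulfonyl)prolinate] (1 mol %), hexanes/toluene, −40 °C → rt, slow addition of 8 (2 equiv); then 50 °C if 9 persists
Reagents that add atoms: none
Why: The dirhodium prolinate turns 8 into a donor/acceptor vinylcarbenoid, which cyclopropanates the electron-rich, unhindered 1,1-disubstituted enol ether olefin of 4 (C7–C8 and C6–C8 form) and not the tetrasubstituted enone olefin. The cis-divinylcyclopropane 9 then undergoes a [3,3] shift through a boat transition state in which C10 bonds to the enone β-carbon C1 and C6–C8 breaks. The closest known reaction type is the tandem cyclopropanation–Cope (formal (4+3)) reaction of vinyldiazoacetates with dienes under chiral dirhodium carboxylate catalysis, including cases that create a quaternary carbon at the diene terminus. The three-membered ring closes by concerted carbene transfer to the olefin, and the seven-membered ring closes by the sigmatropic shift itself, with opening of the cyclopropane, not by a separate cyclisation. The only new stereocentre, C1, is controlled by the catalyst through the enantioface of the enol ether that is cyclopropanated; the boat geometry and the ring-fixed geometry of the C1=C5 olefin (methyl cis to C6) transmit it without loss. The step needs site selectivity, a cis arrangement of the two vinyl groups and one absolute sense; the first comes from the nucleophilicity of the enol ether, the others from the end-on approach to the carbenoid in the chiral pocket. The ethoxy and ester groups on the two ends of the breaking C6–C8 bond weaken it and should offset the retarding effect of the fully substituted terminus. Low temperature, a hydrocarbon medium and slow addition suppress carbene dimerisation and the zwitterionic (3+2) pathway.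

Step 7
Reactants: 10 methyl 6-ethoxy-1β-methyl-4-oxobicyclo[5.3.0]deca-5,8-diene-8-carboxylate
Product: 11 methyl 6-ethoxy-4β-hydroxy-4α-isopropyl-1β-methylbicyclo[5.3.0]deca-5,8-diene-8-carboxylate
Conditions: iPrMgCl, CeCl3, THF, −78 → −40 °C; aq. NaHCO3 quench; used crude
Reagents that add atoms: isopropylmagnesium chloride, CC(C)[Mg]Cl
Why: Organocerium 1,2-addition to the vinylogous ester carbonyl; the weakly basic reagent avoids enolisation and β-hydride reduction and should be faster at this ketone-like carbonyl than at the conjugated methyl ester. The seven-membered ring holds C10 near the plane of the C4–C5=C6 unit and leaves the C1 methyl pseudo-axial on the β-face, so the nucleophile should enter from the α-face and give the 4β-alcohol.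

Step 8
Reactants: 11 methyl 6-ethoxy-4β-hydroxy-4α-isopropyl-1β-methylbicyclo[5.3.0]deca-5,8-diene-8-carboxylate
Product: 12 methyl 5-bromo-4β-hydroxy-4α-isopropyl-1β-methyl-6-oxobicyclo[5.3.0]dec-8-ene-8-carboxylate (C5 epimers, both used)
Conditions: N-bromosuccinimide, NaHCO3, THF/H2O (4:1), 0 °C; used crude
Reagents that add atoms: N-bromosuccinimide, O=C1CCC(=O)N1Br; water, O
Why: Bromohydration of an enol ether: bromine adds at C5, water captures the oxocarbenium ion at C6 and ethanol is lost, all at neutral pH. Acid hydrolysis is avoided because it would ionise the tertiary allylic alcohol and give the transposed enone (Stork–Danheiser pathway); the electron-poor C8=C9 bond does not compete.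

Step 9
Reactants: 12 methyl 5-bromo-4β-hydroxy-4α-isopropyl-1β-methyl-6-oxobicyclo[5.3.0]dec-8-ene-8-carboxylate
Product: 13 methyl 4β-hydroxy-4α-isopropyl-1β-methyl-6-oxo-5αH-bicyclo[5.3.0]dec-8-ene-8-carboxylate (trans-fused)
Conditions: SmI2 (2.5 equiv), THF/MeOH, −78 °C; pH 7 work-up; used at once
Reagents that add atoms: none
Why: Reductive cleavage of an α-bromo ketone by SmI2 gives a samarium enolate that is chelated by the C4 oxygen on the β-face. Methanol should therefore protonate C5 from the α-face, keeping the chelate and giving the trans-fused ketone, which is also the isomer with C6 away from the isopropyl group. The cold, neutral conditions leave the β,γ-double bond in place.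

Step 10
Reactants: 13 methyl 4β-hydroxy-4α-isopropyl-1β-methyl-6-oxo-5αH-bicyclo[5.3.0]dec-8-ene-8-carboxylate
Product: 14 methyl 4β,6α-dihydroxy-4α-isopropyl-1β-methyl-5αH-bicyclo[5.3.0]dec-8-ene-8-carboxylate
Conditions: Me4NBH(OAc)3, MeCN/AcOH (1:1), −30 °C
Reagents that add atoms: none
Why: Evans–Saksena reduction: the C4 hydroxyl exchanges onto boron and hydride is delivered internally to the β-face of the C6 carbonyl, giving the 6α-alcohol (1,3-anti diol); the conjugated ester is not reduced.

Step 11
Reactants: 14 methyl 4β,6α-dihydroxy-4α-isopropyl-1β-methyl-5αH-bicyclo[5.3.0]dec-8-ene-8-carboxylate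
Product: 15 methyl 6α-(tert-butyldimethylsilyloxy)-4β-hydroxy-4α-isopropyl-1β-methyl-5αH-bicyclo[5.3.0]dec-8-ene-8-carboxylate
Conditions: TBSOTf (1.1 equiv), 2,6-lutidine, CH2Cl2, −78 °C
Reagents that add atoms: tert-butyldimethylsilyl triflate, CC(C)(C)[Si](C)(C)OS(=O)(=O)C(F)(F)F
Why: Silylation of the secondary alcohol; at low temperature and with one equivalent the hindered tertiary C4 hydroxyl is left free. The silyl ether reserves C6 for the isovalerate.

Step 12
Reactants: 15 methyl 6α-(tert-butyldimethylsilyloxy)-4β-hydroxy-4α-isopropyl-1β-methyl-5αH-bicyclo[5.3.0]dec-8-ene-8-carboxylate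
Product: 16 methyl 6α-(tert-butyldimethylsilyloxy)-4β,10α-dihydroxy-4α-isopropyl-1β-methyl-5αH-bicyclo[5.3.0]dec-8-ene-8-carboxylate
Conditions: SeO2, 1,4-dioxane, 80 °C
Reagents that add atoms: selenium dioxide, O=[Se]=O
Why: Allylic oxidation by ene reaction and [2,3] shift at the γ-methylene of the unsaturated ester: selenium bonds to the α-carbon C8 and hydrogen is taken from C10, whereas oxidation at C7 would require attack at the electron-poor β-carbon. The pseudo-axial C10 hydrogen anti to the angular methyl is the one aligned with the π-system, so the hydroxyl should appear on the α-face.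

Step 13
Reactants: 16 methyl 6α-(tert-butyldimethylsilyloxy)-4β,10α-dihydroxy-4α-isopropyl-1β-methyl-5αH-bicyclo[5.3.0]dec-8-ene-8-carboxylate
Product: 17 6α-(tert-butyldimethylsilyloxy)-8-(hydroxymethyl)-4α-isopropyl-1β-methyl-5αH-bicyclo[5.3.0]dec-8-ene-4β,10α-diol
Conditions: iBu2AlH (5 equiv), CH2Cl2, −78 → 0 °C; Rochelle salt work-up
Reagents that add atoms: none
Why: 1,2-Reduction of the conjugated ester to the allylic alcohol; the two free hydroxyls only consume reagent and the silyl ether is stable.

Step 14
Reactants: 17 6α-(tert-butyldimethylsilyloxy)-8-(hydroxymethyl)-4α-isopropyl-1β-methyl-5αH-bicyclo[5.3.0]dec-8-ene-4β,10α-diol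
Product: 19 6α-(tert-butyldimethylsilyloxy)-4α-isopropyl-1β,8-dimethyl-5αH-bicyclo[5.3.0]dec-8-ene-4β,10α-diol, via allylic mesylate 18 (not isolated)
Conditions: MsCl (1.05 equiv), Et3N, THF, −30 °C; then LiBHEt3, −30 → 0 °C
Reagents that add atoms: none
Why: The primary allylic hydroxyl is sulfonylated far faster than the neopentyl secondary and the tertiary ones; hydride then displaces the primary sulfonate directly (SN2), which gives the C8 methyl and keeps the C8=C9 bond in place.

Step 15
Reactants: 19 6α-(tert-butyldimethylsilyloxy)-4α-isopropyl-1β,8-dimethyl-5αH-bicyclo[5.3.0]dec-8-ene-4β,10α-diol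
Product: 20 6α-(tert-butyldimethylsilyloxy)-8α,9α-epoxy-4α-isopropyl-1β,8β-dimethyl-5αH-bicyclo[5.3.0]decane-4β,10α-diol
Conditions: VO(acac)2 (5 mol %), tBuOOH, CH2Cl2, 0 °C → rt
Reagents that add atoms: tert-butyl hydroperoxide, CC(C)(C)OO
Why: Vanadium-catalysed epoxidation of a cyclic allylic alcohol: the alkyl peroxide bound to the vanadate ester of the C10 hydroxyl transfers oxygen to the same (α) face, which sets C8 and C9 cis to the C10 oxygen.

Step 16
Reactants: 20 6α-(tert-butyldimethylsilyloxy)-8α,9α-epoxy-4α-isopropyl-1β,8β-dimethyl-5αH-bicyclo[5.3.0]decane-4β,10α-diol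
Product: 21 10α-acetoxy-6α-(tert-butyldimethylsilyloxy)-8α,9α-epoxy-4α-isopropyl-1β,8β-dimethyl-5αH-bicyclo[5.3.0]decan-4β-ol
Conditions: Ac2O, pyridine, DMAP, CH2Cl2, rt
Reagents that add atoms: acetic anhydride, CC(=O)OC(C)=O
Why: DMAP-catalysed acetylation of the only free secondary alcohol; the tertiary C4 hydroxyl does not react and the basic medium protects the epoxide.

Step 17
Reactants: 21 10α-acetoxy-6α-(tert-butyldimethylsilyloxy)-8α,9α-epoxy-4α-isopropyl-1β,8β-dimethyl-5αH-bicyclo[5.3.0]decan-4β-ol
Product: 22 10α-acetoxy-8α,9α-epoxy-4α-isopropyl-1β,8β-dimethyl-5αH-bicyclo[5.3.0]decane-4β,6α-diol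
Conditions: HF·pyridine, pyridine, THF, 0 °C → rt
Reagents that add atoms: none
Why: Fluoride cleavage of the silyl ether in a pyridine-buffered medium, which is neither acidic enough to open the epoxide nor basic enough to cleave or move the acetate.

Step 18
Reactants: 22 10α-acetoxy-8α,9α-epoxy-4α-isopropyl-1β,8β-dimethyl-5αH-bicyclo[5.3.0]decane-4β,6α-diol
Product: 23 10α-acetoxy-8α,9α-epoxy-4β-hydroxy-4α-isopropyl-1β,8β-dimethyl-5αH-bicyclo[5.3.0]dec-6α-yl 3-methylbutanoate (target)
Conditions: 3-methylbutanoic anhydride, Et3N, DMAP, CH2Cl2, rt
Reagents that add atoms: 3-methylbutanoic anhydride, CC(C)CC(=O)OC(=O)CC(C)C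
Why: DMAP-catalysed acylation of the C6 hydroxyl; the tertiary alcohol is inert and the chloride-free conditions leave the epoxide closed.

## Compound list

1 | 3-methylcyclopent-2-en-1-one | CC1=CC(=O)CC1 | starting material
2 | 2-iodo-3-methylcyclopent-2-en-1-one | CC1=C(I)C(=O)CC1 | intermediate
3 | tributyl(1-ethoxyvinyl)stannane | CCCC[Sn](CCCC)(CCCC)C(=C)OCC | starting material
4 | 2-(1-ethoxyvinyl)-3-methylcyclopent-2-en-1-one | C=C(OCC)C1=C(C)CCC1=O | intermediate
5 | methyl acetoacetate | COC(=O)CC(C)=O | starting material
6 | methyl 2-diazo-3-oxobutanoate | COC(=O)C(=[N+]=[N-])C(C)=O | intermediate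
7 | methyl 2-diazo-3-hydroxybutanoate (racemic) | COC(=O)C(=[N+]=[N-])C(C)O | intermediate
8 | methyl 2-diazobut-3-enoate | C=CC(=[N+]=[N-])C(=O)OC | intermediate
9 | methyl 2-ethoxy-2-(2-methyl-5-oxocyclopent-1-en-1-yl)-1-vinylcyclopropane-1-carboxylate, vinyl cis to cyclopentenyl (not isolated) | COC(=O)[C@]1(C=C)C[C@@]1(OCC)C2=C(C)CCC2=O | intermediate
10 | methyl 6-ethoxy-1β-methyl-4-oxobicyclo[5.3.0]deca-5,8-diene-8-carboxylate | COC(=O)C1=CC[C@@]2(C)CCC(=O)C2=C(OCC)C1 | intermediate
11 | methyl 6-ethoxy-4β-hydroxy-4α-isopropyl-1β-methylbicyclo[5.3.0]deca-5,8-diene-8-carboxylate | C1C=C(C(=O)OC)CC(OCC)=C2[C@]1(C)CC[C@@]2(O)C(C)C | intermediate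
12 | methyl 5-bromo-4β-hydroxy-4α-isopropyl-1β-methyl-6-oxobicyclo[5.3.0]dec-8-ene-8-carboxylate (C5 epimers, not controlled) | C1C=C(C(=O)OC)CC(=O)C2(Br)[C@]1(C)CC[C@@]2(O)C(C)C | intermediate
13 | methyl 4β-hydroxy-4α-isopropyl-1β-methyl-6-oxo-5αH-bicyclo[5.3.0]dec-8-ene-8-carboxylate | C1C=C(C(=O)OC)CC(=O)[C@@H]2[C@]1(C)CC[C@@]2(O)C(C)C | intermediate
14 | methyl 4β,6α-dihydroxy-4α-isopropyl-1β-methyl-5αH-bicyclo[5.3.0]dec-8-ene-8-carboxylate | C1C=C(C(=O)OC)C[C@H](O)[C@@H]2[C@]1(C)CC[C@@]2(O)C(C)C | intermediate
15 | methyl 6α-(tert-butyldimethylsilyloxy)-4β-hydroxy-4α-isopropyl-1β-methyl-5αH-bicyclo[5.3.0]dec-8-ene-8-carboxylate | C1C=C(C(=O)OC)C[C@H](O[Si](C)(C)C(C)(C)C)[C@@H]2[C@]1(C)CC[C@@]2(O)C(C)C | intermediate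
16 | methyl 6α-(tert-butyldimethylsilyloxy)-4β,10α-dihydroxy-4α-isopropyl-1β-methyl-5αH-bicyclo[5.3.0]dec-8-ene-8-carboxylate | O[C@@H]1C=C(C(=O)OC)C[C@H](O[Si](C)(C)C(C)(C)C)[C@@H]2[C@]1(C)CC[C@@]2(O)C(C)C | intermediate
17 | 6α-(tert-butyldimethylsilyloxy)-8-(hydroxymethyl)-4α-isopropyl-1β-methyl-5αH-bicyclo[5.3.0]dec-8-ene-4β,10α-diol | O[C@@H]1C=C(CO)C[C@H](O[Si](C)(C)C(C)(C)C)[C@@H]2[C@]1(C)CC[C@@]2(O)C(C)C | intermediate
18 | 8-(methanesulfonyloxymethyl) analogue of 17 (not isolated) | O[C@@H]1C=C(COS(C)(=O)=O)C[C@H](O[Si](C)(C)C(C)(C)C)[C@@H]2[C@]1(C)CC[C@@]2(O)C(C)C | intermediate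
19 | 6α-(tert-butyldimethylsilyloxy)-4α-isopropyl-1β,8-dimethyl-5αH-bicyclo[5.3.0]dec-8-ene-4β,10α-diol | O[C@@H]1C=C(C)C[C@H](O[Si](C)(C)C(C)(C)C)[C@@H]2[C@]1(C)CC[C@@]2(O)C(C)C | intermediate
20 | 6α-(tert-butyldimethylsilyloxy)-8α,9α-epoxy-4α-isopropyl-1β,8β-dimethyl-5αH-bicyclo[5.3.0]decane-4β,10α-diol | O[C@@H]1[C@@H]2O[C@]2(C)C[C@H](O[Si](C)(C)C(C)(C)C)[C@@H]2[C@]1(C)CC[C@@]2(O)C(C)C | intermediate
21 | 10α-acetoxy-6α-(tert-butyldimethylsilyloxy)-8α,9α-epoxy-4α-isopropyl-1β,8β-dimethyl-5αH-bicyclo[5.3.0]decan-4β-ol | CC(=O)O[C@@H]1[C@@H]2O[C@]2(C)C[C@H](O[Si](C)(C)C(C)(C)C)[C@@H]2[C@]1(C)CC[C@@]2(O)C(C)C | intermediate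
22 | 10α-acetoxy-8α,9α-epoxy-4α-isopropyl-1β,8β-dimethyl-5αH-bicyclo[5.3.0]decane-4β,6α-diol | CC(=O)O[C@@H]1[C@@H]2O[C@]2(C)C[C@H](O)[C@@H]2[C@]1(C)CC[C@@]2(O)C(C)C | intermediate
23 | 10α-acetoxy-8α,9α-epoxy-4β-hydroxy-4α-isopropyl-1β,8β-dimethyl-5αH-bicyclo[5.3.0]dec-6α-yl 3-methylbutanoate | CC(=O)O[C@@H]1[C@@H]2O[C@]2(C)C[C@H](OC(=O)CC(C)C)[C@@H]2[C@]1(C)CC[C@@]2(O)C(C)C | target

## Step count and least certain steps

Total step count: 18. Longest linear sequence: 16 steps (5 → 6 → 7 → 8 → 10 → 11 → … → 23; the branch from 1 joins at step 6).

Step 6 (key step). The most likely failure is incomplete enantiocontrol. The alkene is 1,1-disubstituted, the carbenoid is the unsubstituted member of its family, and the Cope terminus is fully substituted. The donor–acceptor cyclopropane may therefore open heterolytically before it rearranges, which erodes the enantiomeric purity and diverts material to a formal (3+2) adduct. The fallback replaces catalyst control by separation of diastereomers. It sets out from 14 of insufficient enantiomeric purity. The C6 hydroxyl is esterified with (S)-2-methoxy-2-phenylacetic acid (DCC, DMAP), giving the (S)-O-methylmandelate F1 together with the diastereomeric ester of the antipode F2. The two are separated by chromatography or crystallisation, and methanolysis of F1 (K2CO3, MeOH) returns to 14.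

Step 9. The most likely failure is protonation of the enolate on the β-face, anti to the isopropyl group, which would give the cis ring fusion. Equilibration by base or acid is not safe at this stage, because enolisation towards C7 would move the C8=C9 bond into conjugation with the ketone. The fallback makes the equilibration safe by taking the double bond away for a time. It sets out from crude 13 containing the 5β-H epimer F3. Radical addition of thiophenol (PhSH, AIBN, benzene, 80 °C) to the unsaturated ester gives the 9-phenylthio ester F4. The trans-fused isomer, with C6 syn to the hydroxyl and anti to isopropyl, should be the more stable, so DBU in CH2Cl2 should now equilibrate C5 to it. Oxidation (NaIO4) gives the sulfoxide F5, and thermal syn-elimination (toluene, 90 °C) restores the conjugated ester and returns to 13.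

Step 7. The most likely failures are β-hydride reduction or enolisation by the secondary Grignard reagent and only moderate discrimination between the two faces of C4, since the controlling centre C1 is two bonds away. The fallback introduces the three carbons in two stages. It sets out from 10. 2-Propenylmagnesium bromide with CeCl3 (a slimmer nucleophile without β-hydrogens) gives the isopropenyl carbinol F6. Hydrogenation of its 1,1-disubstituted olefin with RhCl(PPh3)3 and H2 spares the trisubstituted and tetrasubstituted olefins and returns to 11. Any C4 epimer would be removed by chromatography at the stage of 14.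

Step 12. The most likely failures are sluggish ene reaction of the electron-poor olefin, over-oxidation to the C10 ketone and incomplete α-face selectivity. The fallback builds the C10–O bond by epoxidation instead. It sets out from 15. LDA (2.5 equiv, THF/HMPA, −78 °C) followed by kinetic protonation with AcOH gives the deconjugated β,γ-unsaturated ester F7. mCPBA with NaHCO3 epoxidises the C9=C10 bond from the α-face, anti to the angular methyl, to give the 9α,10α-epoxide F8. DBU opens it by β-elimination from the ester enolate, which returns to 16 with the α-hydroxyl fixed by the epoxide.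

## Further compounds

F1 | step 6 | (S)-2-methoxy-2-phenylacetate of 14 at the C6 oxygen | C1C=C(C(=O)OC)C[C@H](OC(=O)[C@@H](OC)c3ccccc3)[C@@H]2[C@]1(C)CC[C@@]2(O)C(C)C
F2 | step 6 | (S)-2-methoxy-2-phenylacetate of the enantiomer of 14 | C1C=C(C(=O)OC)C[C@@H](OC(=O)[C@@H](OC)c3ccccc3)[C@H]2[C@@]1(C)CC[C@]2(O)C(C)C
F3 | step 9 | 5β-H (cis-fused) epimer of 13 | C1C=C(C(=O)OC)CC(=O)[C@H]2[C@]1(C)CC[C@@]2(O)C(C)C
F4 | step 9 | methyl 4β-hydroxy-4α-isopropyl-1β-methyl-6-oxo-9-(phenylthio)-5αH-bicyclo[5.3.0]decane-8-carboxylate (C8 and C9 not controlled; 5α-H form after equilibration) | C1C(Sc3ccccc3)C(C(=O)OC)CC(=O)[C@@H]2[C@]1(C)CC[C@@]2(O)C(C)C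
F5 | step 9 | sulfoxide of F4 | C1C(S(=O)c3ccccc3)C(C(=O)OC)CC(=O)[C@@H]2[C@]1(C)CC[C@@]2(O)C(C)C
F6 | step 7 | methyl 6-ethoxy-4β-hydroxy-1β-methyl-4α-(prop-1-en-2-yl)bicyclo[5.3.0]deca-5,8-diene-8-carboxylate | C1C=C(C(=O)OC)CC(OCC)=C2[C@]1(C)CC[C@@]2(O)C(C)=C
F7 | step 12 | methyl 6α-(tert-butyldimethylsilyloxy)-4β-hydroxy-4α-isopropyl-1β-methyl-5αH-bicyclo[5.3.0]dec-9-ene-8-carboxylate (C8 not controlled) | C1=CC(C(=O)OC)C[C@H](O[Si](C)(C)C(C)(C)C)[C@@H]2[C@]1(C)CC[C@@]2(O)C(C)C
F8 | step 12 | 9α,10α-epoxide of F7 | O1[C@@H]2[C@H]1C(C(=O)OC)C[C@H](O[Si](C)(C)C(C)(C)C)[C@@H]3[C@]2(C)CC[C@@]3(O)C(C)C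
A1 | alternative 1 | cyclopenta-fused isoxazoline with dithiane at C1 and the C7–C9 (Z)-vinyl iodide chain | CC(C)[C@]12CC[C@](C)(C3SCCCS3)[C@H]1C(C/C(C)=C\I)=NO2
A2 | alternative 1 | 2-(3-isopropyl-1-methylcyclopent-2-en-1-yl)-1,3-dithiane | CC(C)C1=C[C@](C)(CC1)C1SCCCS1
A3 | alternative 1 | (Z)-4-iodo-3-methylbut-3-enenitrile oxide | [O-][N+]#CC/C(C)=C\I
A4 | alternative 2 | 6,9-oxygen-bridged 8-acetoxy-8-methylhydroazulen-10-one, C4 triethylsilyl ether | O=C1[C@@H]2O[C@@H](C[C@]2(C)OC(C)=O)[C@@H]2[C@]1(C)CC[C@@]2(O[Si](CC)(CC)CC)C(C)C
A5 | alternative 2 | cyclopentane diazoketone with the C6 aldehyde at C5 | [N-]=[N+]=CC(=O)[C@@]1(C)CC[C@@](O[Si](CC)(CC)CC)(C(C)C)[C@@H]1C=O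
A6 | alternative 2 | isopropenyl acetate | CC(=C)OC(C)=O
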